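## Retrosynthetic overview

1. The target comes from a fully protected (2S)-flavanone by desilylation and then hydrogenolysis of three benzyl ethers. Ring C is the only ring built and it is closed last. Rings A, B and the guaiacyl ring D are bought.
2. Ring C comes from oxa-Michael closure (O1–C2) of a 2'-hydroxychalcone. The two C2 epimers are then sorted by catalyst-controlled transfer hydrogenation, which leaves the 2S ketone.
3. The chalcone comes from a Claisen–Schmidt aldol condensation. This new C–C bond joins 4,6-di-O-benzylphloroacetophenone (ring A) to an enantiopure ring B aldehyde that already carries the whole side chain.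
4. The side chain comes from an Evans boron aldol (C7''–C8'' bond). The partners are the (R)-4-benzyloxazolidinone imide of a syringate-derived aryloxyacetic acid and O-benzylvanillin. This fixes 8''S and gives the threo series.
5. Threo is converted to erythro by Mitsunobu inversion at C7'' (7''S to 7''R).

Assumption: the SMILES is read as (2S,7''R,8''S), the erythro guaiacylglycerol 8''-O-4' ether of (2S)-dihydrotricin. Locants 7'', 8'' and 9'' are the benzylic CH(OH), the CH(OAr) and the CH2OH. TBS = tert-butyldimethylsilyl, Bn = benzyl.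

## Route

Step 1
Reactants: 1 methyl 4-hydroxy-3,5-dimethoxybenzoate (methyl syringate); 2 tert-butyl bromoacetate
Product: 3 methyl 4-(2-tert-butoxy-2-oxoethoxy)-3,5-dimethoxybenzoate
Conditions: K2CO3, DMF, 50 °C
Reagents that add atoms: none
Why: Williamson ether synthesis, in which the phenoxide displaces bromide from the activated primary alpha-bromo ester by SN2 and neither ester is touched by K2CO3.

Step 2
Reactants: 3 methyl 4-(2-tert-butoxy-2-oxoethoxy)-3,5-dimethoxybenzoate
Product: 4 [2,6-dimethoxy-4-(methoxycarbonyl)phenoxy]acetic acid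
Conditions: TFA/CH2Cl2 (1:3), rt
Reagents that add atoms: none
Why: Acidolysis of the tert-butyl ester through the tert-butyl cation (loss of isobutene) frees only the aliphatic acid, since the methyl ester and aryl methyl ethers are inert to TFA.

Step 3
Reactants: 4 [2,6-dimethoxy-4-(methoxycarbonyl)phenoxy]acetic acid; 5 (R)-4-benzyl-1,3-oxazolidin-2-one
Product: 7 methyl 4-{2-[(4R)-4-benzyl-2-oxo-1,3-oxazolidin-3-yl]-2-oxoethoxy}-3,5-dimethoxybenzoate, via pivalic mixed anhydride 6 (not isolated)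
Conditions: t-BuCOCl, Et3N, THF, -20 °C; then LiCl, 5, -20 °C to rt
Reagents that add atoms: none
Why: Mixed-anhydride N-acylation, in which the LiCl/Et3N-activated oxazolidinone attacks the unhindered aryloxyacetyl carbonyl rather than the pivaloyl carbonyl, so no organolithium base is needed.

Step 4
Reactants: 7 methyl 4-{2-[(4R)-4-benzyl-2-oxo-1,3-oxazolidin-3-yl]-2-oxoethoxy}-3,5-dimethoxybenzoate; 8 4-(benzyloxy)-3-methoxybenzaldehyde (O-benzylvanillin)
Product: 11 methyl 4-{[(1S,2R)-1-[4-(benzyloxy)-3-methoxyphenyl]-3-[(4R)-4-benzyl-2-oxo-1,3-oxazolidin-3-yl]-1-hydroxy-3-oxopropan-2-yl]oxy}-3,5-dimethoxybenzoate (syn aldol adduct), via dibutylboron Z-enolate 9 (not isolated), via dibutylboron aldolate 10 (not isolated)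
Conditions: Bu2BOTf, Et3N, CH2Cl2, -78 to 0 °C; 8, -78 to 0 °C; then H2O2, MeOH, pH 7 KH2PO4/K2HPO4 buffer, 0 °C
Reagents that add atoms: none
Why: Evans syn aldol, in which the Z-boron enolate reacts through a closed Zimmerman–Traxler chair whose one face is shielded by the benzyl group of the (R)-auxiliary, so the C7''–C8'' bond forms with the 2R,3S syn array (7''S,8''S after reduction) and the final 8'' configuration is set here.

Step 5
Reactants: 11 syn aldol adduct
Product: 12 methyl 4-{[(1S,2S)-1-[4-(benzyloxy)-3-methoxyphenyl]-1,3-dihydroxypropan-2-yl]oxy}-3,5-dimethoxybenzoate (threo diol)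
Conditions: NaBH4, THF/H2O (4:1), 0 °C to rt
Reagents that add atoms: none
Why: Reductive auxiliary cleavage, in which hydride attacks the activated imide carbonyl far faster than the electron-rich aromatic methyl ester and both stereocentres stay untouched (C8'' changes descriptor only).

Step 6
Reactants: 12 threo diol
Product: 13 methyl 4-{[(1S,2S)-1-[4-(benzyloxy)-3-methoxyphenyl]-1-hydroxy-3-(TBSO)propan-2-yl]oxy}-3,5-dimethoxybenzoate
Conditions: TBSCl (1.05 equiv), imidazole, CH2Cl2, 0 °C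
Reagents that add atoms: tert-butyldimethylsilyl chloride, CC(C)(C)[Si](C)(C)Cl
Why: Sterically selective silylation, since the primary C9'' hydroxyl reacts much faster than the flanked secondary benzylic hydroxyl.

Step 7
Reactants: 13 threo 9''-O-TBS alcohol
Product: 15 (1R,2S)-1-[4-(benzyloxy)-3-methoxyphenyl]-2-[2,6-dimethoxy-4-(methoxycarbonyl)phenoxy]-3-(TBSO)propyl 4-nitrobenzoate, via alkoxyphosphonium 4-nitrobenzoate 14 (not isolated)
Conditions: 4-O2NC6H4CO2H, PPh3, DIAD, THF, 0 °C to rt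
Reagents that add atoms: 4-nitrobenzoic acid, O=C(O)c1ccc([N+](=O)[O-])cc1
Why: Mitsunobu reaction, in which the acidic 4-nitrobenzoate displaces the oxyphosphonium group by SN2 and inverts C7'' from S to R (threo to erythro), while any retention product from ionisation is a diastereomer removable on silica and so cannot erode enantiopurity.

Step 8
Reactants: 15 erythro 4-nitrobenzoate
Product: 16 methyl 4-{[(1R,2S)-1-[4-(benzyloxy)-3-methoxyphenyl]-1-hydroxy-3-(TBSO)propan-2-yl]oxy}-3,5-dimethoxybenzoate (erythro alcohol)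
Conditions: K2CO3 (0.2 equiv), MeOH/THF, 0 °C to rt
Reagents that add atoms: none
Why: Base-catalysed transesterification cleaves the activated nitrobenzoate at its acyl carbon so the C7''–O bond and its configuration are retained, and exchange at the aromatic methyl ester is degenerate in methanol.

Step 9
Reactants: 16 erythro alcohol
Product: 17 methyl 4-{[(1R,2S)-1-[4-(benzyloxy)-3-methoxyphenyl]-1,3-bis(TBSO)propan-2-yl]oxy}-3,5-dimethoxybenzoate
Conditions: TBSOTf, 2,6-lutidine, CH2Cl2, 0 °C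
Reagents that add atoms: tert-butyldimethylsilyl triflate, CC(C)(C)[Si](C)(C)OS(=O)(=O)C(F)(F)F
Why: Silyl triflate silylation caps the hindered secondary alcohol on oxygen, and the lutidine buffer prevents benzylic ionisation, so C7'' is unchanged and no free hydroxyl remains for the later strong-base step.

Step 10
Reactants: 17 bis-TBS methyl ester
Product: 18 [4-{[(1R,2S)-1-[4-(benzyloxy)-3-methoxyphenyl]-1,3-bis(TBSO)propan-2-yl]oxy}-3,5-dimethoxyphenyl]methanol
Conditions: i-Bu2AlH (2.5 equiv), CH2Cl2, -78 to 0 °C; aq. potassium sodium tartrate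
Reagents that add atoms: none
Why: Hydride reduction of the only ester to the primary benzylic alcohol, with silyl, benzyl and aryl ethers inert to i-Bu2AlH.

Step 11
Reactants: 18 benzylic alcohol
Product: 19 4-{[(1R,2S)-1-[4-(benzyloxy)-3-methoxyphenyl]-1,3-bis(TBSO)propan-2-yl]oxy}-3,5-dimethoxybenzaldehyde
Conditions: MnO2 (15 equiv), CH2Cl2, rt
Reagents that add atoms: none
Why: MnO2 benzylic oxidation stops cleanly at the aldehyde, and the only other benzylic oxygen is silylated.

Step 12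
Reactants: 20 1-(2,4,6-trihydroxyphenyl)ethanone (phloroacetophenone)
Product: 21 1-[2,4-bis(benzyloxy)-6-hydroxyphenyl]ethanone
Conditions: BnBr (2.1 equiv), K2CO3, DMF, 60 °C
Reagents that add atoms: benzyl bromide, BrCc1ccccc1
Why: Twofold Williamson etherification that stops at the dibenzyl ether because the last hydroxyl is held in a strong intramolecular hydrogen bond to the acetyl carbonyl.

Step 13
Reactants: 19 ring B aldehyde; 21 1-[2,4-bis(benzyloxy)-6-hydroxyphenyl]ethanone
Product: 23 (E)-1-[2,4-bis(benzyloxy)-6-hydroxyphenyl]-3-[4-{[(1R,2S)-1-[4-(benzyloxy)-3-methoxyphenyl]-1,3-bis(TBSO)propan-2-yl]oxy}-3,5-dimethoxyphenyl]prop-2-en-1-one (chalcone), via beta-hydroxy ketone 22 (not isolated)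
Conditions: KOH (10 equiv, 50% aq.), EtOH/THF, rt, 48 h; then AcOH to pH 6
Reagents that add atoms: none
Why: Claisen–Schmidt condensation (crossed aldol then E1cB dehydration), in which only 21 can enolise and only 19 is an aldehyde, so the two fragments join cleanly to the conjugated E-enone while the alkyl TBS ethers and the capped side chain withstand ethanolic KOH at rt.

Step 14
Reactants: 23 chalcone
Product: 24 (2RS)-5,7-bis(benzyloxy)-2-[4-{[(1R,2S)-1-[4-(benzyloxy)-3-methoxyphenyl]-1,3-bis(TBSO)propan-2-yl]oxy}-3,5-dimethoxyphenyl]chroman-4-one (about 1:1 C2 epimers)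
Conditions: NaOAc, EtOH, reflux
Reagents that add atoms: none
Why: Intramolecular oxa-Michael addition (6-endo-trig) of the 2'-phenol closes ring C, favoured because the 6'-benzyloxy group twists the enone out of conjugation, and the remote side chain gives no control, so C2 forms as both epimers and recovered chalcone is recycled.

Step 15
Reactants: 24 flavanone epimer mixture
Product: 25 (2S)-5,7-bis(benzyloxy)-2-[4-{[(1R,2S)-1-[4-(benzyloxy)-3-methoxyphenyl]-1,3-bis(TBSO)propan-2-yl]oxy}-3,5-dimethoxyphenyl]chroman-4-one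
Conditions: Cp*RhCl[(R,R)-TsDPEN] (1 mol %), HCO2H/Et3N (5:2), EtOAc, rt, stopped at 52–55% conversion; silica gel
Reagents that add atoms: none
Why: Noyori-type asymmetric transfer hydrogenation run as a kinetic resolution, in which the (R,R)-catalyst makes 4R alcohols and is matched only with the 2R epimer (2,4-cis product), so the 2S ketone is left behind and separated from the polar flavan-4-ol, and the slightly acidic medium excludes retro-oxa-Michael epimerisation.

Step 16
Reactants: 25 (2S)-flavanone bis-TBS ether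
Product: 26 (2S)-5,7-bis(benzyloxy)-2-[4-{[(1R,2S)-1-[4-(benzyloxy)-3-methoxyphenyl]-1,3-dihydroxypropan-2-yl]oxy}-3,5-dimethoxyphenyl]chroman-4-one
Conditions: HF·pyridine, pyridine, THF, 0 °C to rt
Reagents that add atoms: none
Why: Fluoride-driven desilylation at silicon in a buffered, weakly acidic medium leaves both C–O bonds intact (C7'' retained) and avoids the basic conditions that would open the flavanone and scramble C2.

Step 17
Reactants: 26 tri-O-benzyl diol
Product: 27 (2S)-5,7-dihydroxy-2-[4-{[(1R,2S)-1,3-dihydroxy-1-(4-hydroxy-3-methoxyphenyl)propan-2-yl]oxy}-3,5-dimethoxyphenyl]chroman-4-one (target)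
Conditions: H2 (1 atm), 10% Pd/C, EtOAc/EtOH (1:1), rt, stopped at full debenzylation
Reagents that add atoms: none
Why: Catalytic hydrogenolysis removes the three primary O-benzyl groups under neutral conditions much faster than it attacks the hindered secondary benzylic C7''–OH, the C2–O1 bond or the vinylogous-ester ketone, so no stereocentre is touched.

## Compound list

1 | methyl 4-hydroxy-3,5-dimethoxybenzoate (methyl syringate) | COC(=O)c1cc(OC)c(O)c(OC)c1 | starting material
2 | tert-butyl bromoacetate | CC(C)(C)OC(=O)CBr | starting material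
3 | methyl 4-(2-tert-butoxy-2-oxoethoxy)-3,5-dimethoxybenzoate | COC(=O)c1cc(OC)c(OCC(=O)OC(C)(C)C)c(OC)c1 | intermediate
4 | [2,6-dimethoxy-4-(methoxycarbonyl)phenoxy]acetic acid | COC(=O)c1cc(OC)c(OCC(=O)O)c(OC)c1 | intermediate
5 | (R)-4-benzyl-1,3-oxazolidin-2-one | O=C1OC[C@@H](Cc2ccccc2)N1 | starting material
6 | pivalic mixed anhydride of 4 (not isolated) | COC(=O)c1cc(OC)c(OCC(=O)OC(=O)C(C)(C)C)c(OC)c1 | intermediate
7 | methyl 4-{2-[(4R)-4-benzyl-2-oxo-1,3-oxazolidin-3-yl]-2-oxoethoxy}-3,5-dimethoxybenzoate | COC(=O)c1cc(OC)c(OCC(=O)N2C(=O)OC[C@H]2Cc2ccccc2)c(OC)c1 | intermediate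
8 | 4-(benzyloxy)-3-methoxybenzaldehyde | COc1cc(C=O)ccc1OCc1ccccc1 | starting material
9 | (Z)-dibutylboron enolate of 7 (not isolated) | COC(=O)c1cc(OC)c(O/C=C(\OB(CCCC)CCCC)N2C(=O)OC[C@H]2Cc2ccccc2)c(OC)c1 | intermediate
10 | dibutylboron aldolate of 11 (not isolated) | COc1cc([C@H](OB(CCCC)CCCC)[C@H](C(=O)N2C(=O)OC[C@H]2Cc2ccccc2)Oc2c(OC)cc(C(=O)OC)cc2OC)ccc1OCc1ccccc1 | intermediate
11 | syn aldol adduct, (1S,2R) in the propanoyl chain, (4R)-auxiliary | COc1cc([C@H](O)[C@H](C(=O)N2C(=O)OC[C@H]2Cc2ccccc2)Oc2c(OC)cc(C(=O)OC)cc2OC)ccc1OCc1ccccc1 | intermediate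
12 | threo diol, (7''S,8''S) | COc1cc([C@H](O)[C@H](CO)Oc2c(OC)cc(C(=O)OC)cc2OC)ccc1OCc1ccccc1 | intermediate
13 | threo 9''-O-TBS alcohol, (7''S,8''S) | COc1cc([C@H](O)[C@H](CO[Si](C)(C)C(C)(C)C)Oc2c(OC)cc(C(=O)OC)cc2OC)ccc1OCc1ccccc1 | intermediate
14 | C7''-oxytriphenylphosphonium 4-nitrobenzoate of 13 (not isolated) | COc1cc([C@H](O[P+](c2ccccc2)(c2ccccc2)c2ccccc2)[C@H](CO[Si](C)(C)C(C)(C)C)Oc2c(OC)cc(C(=O)OC)cc2OC)ccc1OCc1ccccc1.[O-]C(=O)c1ccc([N+](=O)[O-])cc1 | intermediate
15 | erythro 7''-O-(4-nitrobenzoate), (7''R,8''S) | COc1cc([C@@H](OC(=O)c2ccc([N+](=O)[O-])cc2)[C@H](CO[Si](C)(C)C(C)(C)C)Oc2c(OC)cc(C(=O)OC)cc2OC)ccc1OCc1ccccc1 | intermediate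
16 | erythro 9''-O-TBS alcohol, (7''R,8''S) | COc1cc([C@@H](O)[C@H](CO[Si](C)(C)C(C)(C)C)Oc2c(OC)cc(C(=O)OC)cc2OC)ccc1OCc1ccccc1 | intermediate
17 | erythro 7'',9''-bis-O-TBS methyl ester | COc1cc([C@@H](O[Si](C)(C)C(C)(C)C)[C@H](CO[Si](C)(C)C(C)(C)C)Oc2c(OC)cc(C(=O)OC)cc2OC)ccc1OCc1ccccc1 | intermediate
18 | erythro bis-O-TBS ring B benzylic alcohol | COc1cc([C@@H](O[Si](C)(C)C(C)(C)C)[C@H](CO[Si](C)(C)C(C)(C)C)Oc2c(OC)cc(CO)cc2OC)ccc1OCc1ccccc1 | intermediate
19 | erythro bis-O-TBS ring B aldehyde | COc1cc([C@@H](O[Si](C)(C)C(C)(C)C)[C@H](CO[Si](C)(C)C(C)(C)C)Oc2c(OC)cc(C=O)cc2OC)ccc1OCc1ccccc1 | intermediate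
20 | 1-(2,4,6-trihydroxyphenyl)ethanone | CC(=O)c1c(O)cc(O)cc1O | starting material
21 | 1-[2,4-bis(benzyloxy)-6-hydroxyphenyl]ethanone | CC(=O)c1c(O)cc(OCc2ccccc2)cc1OCc1ccccc1 | intermediate
22 | beta-hydroxy ketone (aldol, both carbinol epimers, not isolated) | COc1cc([C@@H](O[Si](C)(C)C(C)(C)C)[C@H](CO[Si](C)(C)C(C)(C)C)Oc2c(OC)cc(C(O)CC(=O)c3c(O)cc(OCc4ccccc4)cc3OCc3ccccc3)cc2OC)ccc1OCc1ccccc1 | intermediate
23 | (E)-chalcone | COc1cc([C@@H](O[Si](C)(C)C(C)(C)C)[C@H](CO[Si](C)(C)C(C)(C)C)Oc2c(OC)cc(/C=C/C(=O)c3c(O)cc(OCc4ccccc4)cc3OCc3ccccc3)cc2OC)ccc1OCc1ccccc1 | intermediate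
24 | protected flavanone, (2RS,7''R,8''S) | COc1cc([C@@H](O[Si](C)(C)C(C)(C)C)[C@H](CO[Si](C)(C)C(C)(C)C)Oc2c(OC)cc(C3CC(=O)c4c(OCc5ccccc5)cc(OCc5ccccc5)cc4O3)cc2OC)ccc1OCc1ccccc1 | intermediate
25 | protected flavanone, (2S,7''R,8''S) | COc1cc([C@@H](O[Si](C)(C)C(C)(C)C)[C@H](CO[Si](C)(C)C(C)(C)C)Oc2c(OC)cc([C@@H]3CC(=O)c4c(OCc5ccccc5)cc(OCc5ccccc5)cc4O3)cc2OC)ccc1OCc1ccccc1 | intermediate
26 | tri-O-benzyl diol, (2S,7''R,8''S) | COc1cc([C@@H](O)[C@H](CO)Oc2c(OC)cc([C@@H]3CC(=O)c4c(OCc5ccccc5)cc(OCc5ccccc5)cc4O3)cc2OC)ccc1OCc1ccccc1 | intermediate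
27 | (2S)-5,7-dihydroxy-2-[4-{[(1R,2S)-1,3-dihydroxy-1-(4-hydroxy-3-methoxyphenyl)propan-2-yl]oxy}-3,5-dimethoxyphenyl]chroman-4-one | COc1cc([C@@H](O)[C@H](CO)Oc2c(OC)cc([C@@H]3CC(=O)c4c(O)cc(O)cc4O3)cc2OC)ccc1O | target

## Step count and risks

Total step count: 17. Longest linear sequence: 16 (steps 1–11 and 13–17, from 1). Step 12 is the one-step side branch.

**Step 7, Mitsunobu inversion.** The carbinol is hindered and electron-rich, so it may react slowly or ionise. The fallback sets out from 13 and comes back at 16, and replaces substitution by an oxidation and reduction pair. Dess–Martin periodinane buffered with NaHCO3 in CH2Cl2 gives methyl 4-{[(2S)-1-[4-(benzyloxy)-3-methoxyphenyl]-1-oxo-3-(TBSO)propan-2-yl]oxy}-3,5-dimethoxybenzoate F1. This ketone is reduced at once with Zn(BH4)2 in Et2O at -30 °C. Zinc ties the carbonyl oxygen to the aryloxy oxygen in a Cram chelate, and hydride enters from the side of the small C8'' hydrogen. This gives the anti (erythro) alcohol 16. The minor diastereomer is 13 itself and is fed back.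

**Step 15, kinetic resolution.** The ketone is flanked by the 5-benzyloxy group and may react slowly or with low selectivity. The fallback sets out from 24 and comes back at 25, and replaces the chemical resolution by a physical one. The two C2 epimers are diastereomers and are separated by preparative HPLC on an amylose tris(3,5-dimethylphenylcarbamate) phase. The unwanted (2R)-5,7-bis(benzyloxy)flavanone epimer F2 is re-equilibrated to 24 with NaOAc in refluxing EtOH through the chalcone 23 and recycled.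

**Step 17, hydrogenolysis.** The free C7'' benzylic alcohol or the C2–O1 bond may be over-reduced. The fallback sets out from 25 and comes back at 27, and reverses the order of the two deprotections. Hydrogenolysis (H2, 10% Pd/C, EtOAc/EtOH) is run while C7''–O still carries the bulky silyl group, which keeps that benzylic C–O bond off the catalyst. This gives (2S)-5,7-dihydroxy-2-[4-{[(1R,2S)-1-(4-hydroxy-3-methoxyphenyl)-1,3-bis(TBSO)propan-2-yl]oxy}-3,5-dimethoxyphenyl]chroman-4-one F3. The two silyl ethers are then removed with Et3N·3HF in MeCN/THF at rt, a near-neutral medium that neither epimerises C2 nor forms a quinone methide, and this gives 27.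

## Further compounds

F1 | step 7 | methyl 4-{[(2S)-1-[4-(benzyloxy)-3-methoxyphenyl]-1-oxo-3-(TBSO)propan-2-yl]oxy}-3,5-dimethoxybenzoate | COc1cc(C(=O)[C@H](CO[Si](C)(C)C(C)(C)C)Oc2c(OC)cc(C(=O)OC)cc2OC)ccc1OCc1ccccc1
F2 | step 15 | (2R)-5,7-bis(benzyloxy)flavanone epimer of 25, (2R,7''R,8''S) | COc1cc([C@@H](O[Si](C)(C)C(C)(C)C)[C@H](CO[Si](C)(C)C(C)(C)C)Oc2c(OC)cc([C@H]3CC(=O)c4c(OCc5ccccc5)cc(OCc5ccccc5)cc4O3)cc2OC)ccc1OCc1ccccc1
F3 | step 17 | (2S)-5,7-dihydroxy-2-[4-{[(1R,2S)-1-(4-hydroxy-3-methoxyphenyl)-1,3-bis(TBSO)propan-2-yl]oxy}-3,5-dimethoxyphenyl]chroman-4-one | COc1cc([C@@H](O[Si](C)(C)C(C)(C)C)[C@H](CO[Si](C)(C)C(C)(C)C)Oc2c(OC)cc([C@@H]3CC(=O)c4c(O)cc(O)cc4O3)cc2OC)ccc1O
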